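The furofuran is traced back to the open chain C7–C8–C8'–C7', whose inner carbons lie on the four-carbon unit C9–C8–C8'–C9' between rings C and B. That unit is a chiral butenolide: C7' of ring B, made nucleophilic as a lithiated dithiane, attacks C8', and the enolate so formed takes the ring C aldehyde at C8. One operation thus makes the C7'–C8' and C8–C7 bonds and sets C8' and C8 from the acetal centre C9'. The precursors are (5S)-5-(d-menthyloxy)furan-2(5H)-one 4, allyl-protected vanillin dithiane 7 and silylated syringaldehyde 9. The C8''–O–C4' side chain is added last by an auxiliary-controlled syn-aldol.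

Key step: step 6

Numbering used: ring C (syringyl)–C7–C8–C9; ring B (central guaiacyl)–C7'–C8'–C9'; ring A (terminal guaiacyl)–C7''–C8''–C9''. The target is (7R,8S,7'R,8'S,7''S,8''S).

Remark on the chemistry: (+)-menthol is (1S,2R,5S), its crystalline acetal is taken to be the (5S) epimer, and addition anti to the menthyloxy group leads to the (8S,8'S) core.

Assumption: 12 and 13 are drawn as the (7R) carbinol and 14 as a mixture at C7'. The other carbinol epimers are carried along, because step 9 re-forms both benzylic C–O bonds.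

Step 1
Reactants: 1 furfural
Product: 2 5-hydroxyfuran-2(5H)-one (racemic)
Conditions: O2, hν (visible), rose bengal (cat.), MeOH, rt
Reagents that add atoms: dioxygen, O=O
Why: Sensitised singlet-oxygen [4+2] cycloaddition to the furan gives an endoperoxide whose hemiacetal with methanol fragments to the hydroxybutenolide (furan photooxygenation), the formyl carbon leaving as methyl formate; the new hemiacetal carbon is racemic and is sorted out in step 2.

Step 2
Reactants: 2 5-hydroxyfuran-2(5H)-one; 3 (+)-menthol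
Product: 4 (5S)-5-{[(1S,2R,5S)-2-isopropyl-5-methylcyclohexyl]oxy}furan-2(5H)-one
Conditions: CSA (cat.), toluene, reflux (Dean–Stark); crystallisation from petroleum ether, −20 °C; mother liquor re-equilibrated (CSA) and recrystallised
Reagents that add atoms: none
Why: Acid-catalysed acetalisation of the cyclic hemiacetal gives both C5 epimers, which equilibrate through the oxocarbenium ion, so crystallisation with recycling of the mother liquor should deliver the single (5S) epimer (crystallisation-driven epimer selection).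

Step 3
Reactants: 5 vanillin
Product: 6 4-(allyloxy)-3-methoxybenzaldehyde
Conditions: allyl bromide, K2CO3, DMF, rt
Reagents that add atoms: allyl bromide, C=CCBr
Why: Williamson ether synthesis on the phenoxide, installing a group that survives organolithium, hydride and acid and is later removed without touching a silyl ether.

Step 4
Reactants: 6 4-(allyloxy)-3-methoxybenzaldehyde
Product: 7 2-[4-(allyloxy)-3-methoxyphenyl]-1,3-dithiane
Conditions: HS(CH2)3SH, BF3·OEt2 (10 mol %), CH2Cl2, 0 °C → rt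
Reagents that add atoms: propane-1,3-dithiol, SCCCS
Why: Lewis-acid-catalysed dithioacetalisation of an aromatic aldehyde, with the allyl aryl ether untouched by catalytic BF3·OEt2 at this temperature.

Step 5
Reactants: 8 syringaldehyde
Product: 9 3,5-dimethoxy-4-(triisopropylsilyloxy)benzaldehyde
Conditions: TIPSCl, imidazole, DMF, rt → 40 °C
Reagents that add atoms: chlorotriisopropylsilane, CC(C)[Si](Cl)(C(C)C)C(C)C
Why: Silylation of a phenol; the bulky silyl ether flanked by two methoxy groups should withstand the lithiated nucleophile, LiAlH4, mild acid and zerovalent palladium and still fall to fluoride at the end.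

Step 6
Reactants: 7 2-[4-(allyloxy)-3-methoxyphenyl]-1,3-dithiane; 4 (5S)-5-(d-menthyloxy)furan-2(5H)-one; 9 3,5-dimethoxy-4-(triisopropylsilyloxy)benzaldehyde
Product: 12 (3R,4S,5S)-4-{2-[4-(allyloxy)-3-methoxyphenyl]-1,3-dithian-2-yl}-3-{(R)-[3,5-dimethoxy-4-(triisopropylsilyloxy)phenyl](hydroxy)methyl}-5-(d-menthyloxy)dihydrofuran-2(3H)-one, via lithiated dithiane 10 (not isolated), via lithium lactone enolate 11 (not isolated)
Conditions: n-BuLi, THF, −78 °C; then 4, −78 °C; then 9, −78 °C; sat. aq. NH4Cl, −78 °C → rt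
Reagents that add atoms: none
Why: n-BuLi removes the C2 proton of 7, and the sulfur-stabilised benzylic carbanion 10 adds 1,4 to butenolide 4 at C8' to give lithium enolate 11, which then adds through C8 to the carbonyl of 9 in a lithium aldol. The closest known reaction type is the tandem conjugate addition–enolate trapping of lithiated 2-aryl-1,3-dithianes on 5-alkoxyfuran-2(5H)-ones, a Michael-initiated three-component coupling. No ring is closed. C8' is set by the C9' acetal centre, because the menthyloxy group blocks one face of the flat butenolide and the nucleophile enters anti to it; C8 is set by the new dithianyl group on C8', which sends the aldehyde to the opposite face and gives the 3,4-trans lactone; C7 is set only by the aldol transition state and is the least controlled centre, which is tolerated because C7 is re-formed in step 9. The step needs 1,4- over 1,2-addition and complete conjugate addition before the aldehyde arrives: the soft, hindered, aryl-stabilised anion at −78 °C favours the β-carbon of the unsaturated lactone, and 9 is added only after 4 is consumed.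

Step 7
Reactants: 12 dithianyl aldol lactone
Product: 13 (3R,4S,5S)-4-[4-(allyloxy)-3-methoxybenzoyl]-3-{(R)-[3,5-dimethoxy-4-(triisopropylsilyloxy)phenyl](hydroxy)methyl}-5-(d-menthyloxy)dihydrofuran-2(3H)-one
Conditions: MeI (excess), CaCO3, MeCN/H2O (9:1), 45 °C
Reagents that add atoms: water, O
Why: Alkylative dithiane hydrolysis, in which S-methylation opens the ring to an aryl-stabilised thionium ion that water turns into the ketone under carbonate buffering that spares the terminal alkene, the silyl ether and the acetal; no stereocentre is formed, and any hemiketal between the C7 hydroxyl and the ketone is reduced through its open form in step 8.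

Step 8
Reactants: 13 keto lactone
Product: 14 (1R,2S,3S,4RS)-4-[4-(allyloxy)-3-methoxyphenyl]-1-[3,5-dimethoxy-4-(triisopropylsilyloxy)phenyl]-2,3-bis(hydroxymethyl)butane-1,4-diol
Conditions: LiAlH4, THF, 0 °C → rt; aqueous NaOH work-up
Reagents that add atoms: none
Why: Hydride reduction with LiAlH4 converts the ketone into the C7' carbinol (configuration uncontrolled and not needed) and opens the lactone and the menthyl acetal through the aldehydes to the C9 and C9' primary alcohols with release of menthol, while C7, C8 and C8' are untouched.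

Step 9
Reactants: 14 tetraol
Product: 15 (1R,3aS,4R,6aS)-1-[4-(allyloxy)-3-methoxyphenyl]-4-[3,5-dimethoxy-4-(triisopropylsilyloxy)phenyl]tetrahydro-1H,3H-furo[3,4-c]furan
Conditions: CSA (10 mol %), CH2Cl2, 4 Å molecular sieves, 0 °C → rt
Reagents that add atoms: none
Why: Acid-catalysed double cycloetherification (benzylic SN1), in which each para-oxygenated benzylic carbinol ionises to a quinone-methide-like cation that the 1,4-related primary hydroxyl captures in a 5-exo closure, the aryl group taking the exo position on the cis-fused bicycle fixed by C8 and C8', which should set C7 and C7' as R,R whatever the carbinol configurations were.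

Step 10
Reactants: 15 allyl-protected furofuran
Product: 16 4-{(1R,3aS,4R,6aS)-4-[3,5-dimethoxy-4-(triisopropylsilyloxy)phenyl]tetrahydro-1H,3H-furo[3,4-c]furan-1-yl}-2-methoxyphenol
Conditions: Pd(PPh3)4 (5 mol %), morpholine, THF, rt
Reagents that add atoms: none
Why: Tsuji–Trost-type deallylation, in which zerovalent palladium ionises the allyl aryl ether to a π-allyl complex that morpholine intercepts, leaving the silyl ether and the benzylic ethers intact.

Step 11
Reactants: 17 (R)-4-benzyloxazolidin-2-one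
Product: 18 (R)-4-benzyl-3-(bromoacetyl)oxazolidin-2-one
Conditions: n-BuLi, THF, −78 °C; BrCH2COBr, −78 → 0 °C
Reagents that add atoms: bromoacetyl bromide, BrCC(Br)=O
Why: N-acylation of the lithiated oxazolidinone by an acid bromide, which is faster than displacement of the α-bromide at low temperature; the stereocentre of the auxiliary is not involved.

Step 12
Reactants: 16 ring B phenol; 18 (R)-4-benzyl-3-(bromoacetyl)oxazolidin-2-one
Product: 19 (R)-4-benzyl-3-[2-(4-{(1R,3aS,4R,6aS)-4-[3,5-dimethoxy-4-(triisopropylsilyloxy)phenyl]tetrahydro-1H,3H-furo[3,4-c]furan-1-yl}-2-methoxyphenoxy)acetyl]oxazolidin-2-one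
Conditions: K2CO3, acetone, rt
Reagents that add atoms: none
Why: Williamson alkylation of the ring B phenoxide by an α-bromo imide, an activated SN2 electrophile that should react at room temperature faster than the imide is cleaved.

Step 13
Reactants: 5 vanillin
Product: 20 3-methoxy-4-(triisopropylsilyloxy)benzaldehyde
Conditions: TIPSCl, imidazole, DMF, rt
Reagents that add atoms: chlorotriisopropylsilane, CC(C)[Si](Cl)(C(C)C)C(C)C
Why: Silylation of the phenol, chosen so that rings A and C are unmasked together in step 16.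

Step 14
Reactants: 19 aryloxyacetyl imide; 20 3-methoxy-4-(triisopropylsilyloxy)benzaldehyde
Product: 22 (R)-4-benzyl-3-{(2R,3S)-2-[ring B aryloxy group of 19]-3-hydroxy-3-[3-methoxy-4-(triisopropylsilyloxy)phenyl]propanoyl}oxazolidin-2-one, via dibutylboron Z-enolate 21 (not isolated)
Conditions: Et3N then Bu2BOTf, CH2Cl2, −78 → 0 °C; then 20, −78 → 0 °C; pH 7 buffer, MeOH, 30% H2O2, 0 °C
Reagents that add atoms: none
Why: Evans syn-aldol, in which soft enolisation gives the Z boron enolate 21 that adds through a chair Zimmerman–Traxler transition state on the enolate face away from the benzyl group of the (R)-auxiliary, setting C8'' and C7'' in the syn (threo) relationship with the absolute sense that becomes (7''S,8''S) after reduction.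

Step 15
Reactants: 22 aldol adduct
Product: 23 (1S,2S)-2-(4-{(1R,3aS,4R,6aS)-4-[3,5-dimethoxy-4-(triisopropylsilyloxy)phenyl]tetrahydro-1H,3H-furo[3,4-c]furan-1-yl}-2-methoxyphenoxy)-1-[3-methoxy-4-(triisopropylsilyloxy)phenyl]propane-1,3-diol
Conditions: LiBH4, MeOH (1 equiv), THF, 0 °C
Reagents that add atoms: none
Why: Reductive cleavage of the N-acyl oxazolidinone with LiBH4 gives the primary alcohol C9'' and returns the auxiliary, without epimerising C8'' or touching the silyl ethers.

Step 16
Reactants: 23 bis-silyl ether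
Product: 24 4-[(1S,2S)-1,3-dihydroxy-2-{4-[(1R,3aS,4R,6aS)-4-(4-hydroxy-3,5-dimethoxyphenyl)tetrahydro-1H,3H-furo[3,4-c]furan-1-yl]-2-methoxyphenoxy}propyl]-2-methoxyphenol (CNP0255927.3)
Conditions: TBAF, AcOH, THF, 0 °C
Reagents that add atoms: none
Why: Fluoride-induced cleavage of both aryl silyl ethers, buffered with acetic acid so that the liberated p-hydroxybenzyl alcohol is not exposed to free phenoxide.

Compound list
1 | furfural | O=Cc1ccco1 | starting material
2 | 5-hydroxyfuran-2(5H)-one (racemic) | O=C1OC(O)C=C1 | intermediate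
3 | (+)-menthol, (1S,2R,5S)-2-isopropyl-5-methylcyclohexan-1-ol | CC(C)[C@H]1CC[C@H](C)C[C@@H]1O | starting material
4 | (5S)-5-{[(1S,2R,5S)-2-isopropyl-5-methylcyclohexyl]oxy}furan-2(5H)-one | O=C1O[C@H](O[C@H]2C[C@@H](C)CC[C@@H]2C(C)C)C=C1 | intermediate
5 | vanillin | COc1cc(C=O)ccc1O | starting material
6 | 4-(allyloxy)-3-methoxybenzaldehyde | COc1cc(C=O)ccc1OCC=C | intermediate
7 | 2-[4-(allyloxy)-3-methoxyphenyl]-1,3-dithiane | C=CCOc1ccc(C2SCCCS2)cc1OC | intermediate
8 | syringaldehyde | COc1cc(C=O)cc(OC)c1O | starting material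
9 | 3,5-dimethoxy-4-(triisopropylsilyloxy)benzaldehyde | COc1cc(C=O)cc(OC)c1O[Si](C(C)C)(C(C)C)C(C)C | intermediate
10 | 2-lithio-2-[4-(allyloxy)-3-methoxyphenyl]-1,3-dithiane | [Li]C1(c2ccc(OCC=C)c(OC)c2)SCCCS1 | intermediate
11 | lithium enolate of (4S,5S)-4-{2-[4-(allyloxy)-3-methoxyphenyl]-1,3-dithian-2-yl}-5-(d-menthyloxy)dihydrofuran-2(3H)-one | [Li]OC1=C[C@H](C2(c3ccc(OCC=C)c(OC)c3)SCCCS2)[C@@H](O[C@H]2C[C@@H](C)CC[C@@H]2C(C)C)O1 | intermediate
12 | (3R,4S,5S)-4-{2-[4-(allyloxy)-3-methoxyphenyl]-1,3-dithian-2-yl}-3-{(R)-[3,5-dimethoxy-4-(triisopropylsilyloxy)phenyl](hydroxy)methyl}-5-(d-menthyloxy)dihydrofuran-2(3H)-one | O=C1O[C@H](O[C@H]2C[C@@H](C)CC[C@@H]2C(C)C)[C@@H](C2(c3ccc(OCC=C)c(OC)c3)SCCCS2)[C@@H]1[C@@H](O)c1cc(OC)c(O[Si](C(C)C)(C(C)C)C(C)C)c(OC)c1 | intermediate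
13 | (3R,4S,5S)-4-[4-(allyloxy)-3-methoxybenzoyl]-3-{(R)-[3,5-dimethoxy-4-(triisopropylsilyloxy)phenyl](hydroxy)methyl}-5-(d-menthyloxy)dihydrofuran-2(3H)-one | O=C1O[C@H](O[C@H]2C[C@@H](C)CC[C@@H]2C(C)C)[C@@H](C(=O)c2ccc(OCC=C)c(OC)c2)[C@@H]1[C@@H](O)c1cc(OC)c(O[Si](C(C)C)(C(C)C)C(C)C)c(OC)c1 | intermediate
14 | (1R,2S,3S,4RS)-4-[4-(allyloxy)-3-methoxyphenyl]-1-[3,5-dimethoxy-4-(triisopropylsilyloxy)phenyl]-2,3-bis(hydroxymethyl)butane-1,4-diol (C7' epimers) | C=CCOc1ccc(C(O)[C@H](CO)[C@@H](CO)[C@@H](O)c2cc(OC)c(O[Si](C(C)C)(C(C)C)C(C)C)c(OC)c2)cc1OC | intermediate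
15 | (1R,3aS,4R,6aS)-1-[4-(allyloxy)-3-methoxyphenyl]-4-[3,5-dimethoxy-4-(triisopropylsilyloxy)phenyl]tetrahydro-1H,3H-furo[3,4-c]furan | C=CCOc1ccc([C@@H]2OC[C@@H]3[C@H]2CO[C@H]3c2cc(OC)c(O[Si](C(C)C)(C(C)C)C(C)C)c(OC)c2)cc1OC | intermediate
16 | 4-{(1R,3aS,4R,6aS)-4-[3,5-dimethoxy-4-(triisopropylsilyloxy)phenyl]tetrahydro-1H,3H-furo[3,4-c]furan-1-yl}-2-methoxyphenol | Oc1ccc([C@@H]2OC[C@@H]3[C@H]2CO[C@H]3c2cc(OC)c(O[Si](C(C)C)(C(C)C)C(C)C)c(OC)c2)cc1OC | intermediate
17 | (R)-4-benzyloxazolidin-2-one | O=C1N[C@H](Cc2ccccc2)CO1 | starting material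
18 | (R)-4-benzyl-3-(bromoacetyl)oxazolidin-2-one | O=C(CBr)N1[C@H](Cc2ccccc2)COC1=O | intermediate
19 | (R)-4-benzyl-3-[2-(4-{(1R,3aS,4R,6aS)-4-[3,5-dimethoxy-4-(triisopropylsilyloxy)phenyl]tetrahydro-1H,3H-furo[3,4-c]furan-1-yl}-2-methoxyphenoxy)acetyl]oxazolidin-2-one | O=C(COc1ccc([C@@H]2OC[C@@H]3[C@H]2CO[C@H]3c2cc(OC)c(O[Si](C(C)C)(C(C)C)C(C)C)c(OC)c2)cc1OC)N1[C@H](Cc2ccccc2)COC1=O | intermediate
20 | 3-methoxy-4-(triisopropylsilyloxy)benzaldehyde | COc1cc(C=O)ccc1O[Si](C(C)C)(C(C)C)C(C)C | intermediate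
21 | dibutylboron (Z)-enolate of 19 | CCCCB(CCCC)O/C(=C\Oc1ccc([C@@H]2OC[C@@H]3[C@H]2CO[C@H]3c2cc(OC)c(O[Si](C(C)C)(C(C)C)C(C)C)c(OC)c2)cc1OC)N1[C@H](Cc2ccccc2)COC1=O | intermediate
22 | (R)-4-benzyl-3-{(2R,3S)-2-(4-{(1R,3aS,4R,6aS)-4-[3,5-dimethoxy-4-(triisopropylsilyloxy)phenyl]tetrahydro-1H,3H-furo[3,4-c]furan-1-yl}-2-methoxyphenoxy)-3-hydroxy-3-[3-methoxy-4-(triisopropylsilyloxy)phenyl]propanoyl}oxazolidin-2-one | O=C([C@H](Oc1ccc([C@@H]2OC[C@@H]3[C@H]2CO[C@H]3c2cc(OC)c(O[Si](C(C)C)(C(C)C)C(C)C)c(OC)c2)cc1OC)[C@@H](O)c1ccc(O[Si](C(C)C)(C(C)C)C(C)C)c(OC)c1)N1[C@H](Cc2ccccc2)COC1=O | intermediate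
23 | (1S,2S)-2-(4-{(1R,3aS,4R,6aS)-4-[3,5-dimethoxy-4-(triisopropylsilyloxy)phenyl]tetrahydro-1H,3H-furo[3,4-c]furan-1-yl}-2-methoxyphenoxy)-1-[3-methoxy-4-(triisopropylsilyloxy)phenyl]propane-1,3-diol | COc1cc([C@H](O)[C@H](CO)Oc2ccc([C@@H]3OC[C@@H]4[C@H]3CO[C@H]4c3cc(OC)c(O[Si](C(C)C)(C(C)C)C(C)C)c(OC)c3)cc2OC)ccc1O[Si](C(C)C)(C(C)C)C(C)C | intermediate
24 | 4-[(1S,2S)-1,3-dihydroxy-2-{4-[(1R,3aS,4R,6aS)-4-(4-hydroxy-3,5-dimethoxyphenyl)tetrahydro-1H,3H-furo[3,4-c]furan-1-yl]-2-methoxyphenoxy}propyl]-2-methoxyphenol | COc1cc([C@H](O)[C@H](CO)Oc2ccc([C@@H]3OC[C@@H]4[C@H]3CO[C@H]4c3cc(OC)c(O)c(OC)c3)cc2OC)ccc1O | target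

Total step count: 16. Longest linear sequence: 11 steps (1, 2, 6, 7, 8, 9, 10, 12, 14, 15, 16; the branch from vanillin through steps 3 and 4 is equally long).

Steps most likely to fail

Step 6. The enolate may be quenched by proton transfer or may add poorly to the hindered, electron-rich aldehyde, and leftover lithiated dithiane may attack the aldehyde directly. The coupling would then be run in two stages. Dithiane 7 is lithiated (n-BuLi, THF, −78 °C), added to 4 and the mixture is quenched with NH4Cl to give the isolated conjugate adduct (4S,5S)-4-{2-[4-(allyloxy)-3-methoxyphenyl]-1,3-dithian-2-yl}-5-(d-menthyloxy)dihydrofuran-2(3H)-one F1. Deprotonation of F1 with LiN(iPr)2 (THF, −78 °C) re-forms enolate 11 free of dithiane anion, and 9 is added in excess. This sets out from 7 and 4 and comes back at 12.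

Step 9. Reversible ionisation may scramble C7 or C7' to endo-aryl epimers, or the C7' cation may be held by the C7 hydroxyl as a 2,5-diaryltetrahydrofuran. The closure would then be done by sulfonate activation under basic buffering instead of acid catalysis. Tetraol 14 with MsCl in pyridine (0 °C → rt) should form benzylic mesylates that ionise and are captured by the primary hydroxyls irreversibly, since no acid is present to reopen the product. This sets out from 14 and comes back at 15; it makes no new compound (F0).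

Step 14. The boron triflate may ionise the benzylic ethers of the furofuran and erode C7 or C7', or the enolate may add sluggishly to the electron-rich aldehyde. The side chain would then be built by catalytic reduction in place of the auxiliary aldol.
- Aldehyde 20 is homologated with ethyl diazoacetate (SnCl2 cat., CH2Cl2; Roskamp reaction) to ethyl 3-[3-methoxy-4-(triisopropylsilyloxy)phenyl]-3-oxopropanoate F2.
- Chlorination (SO2Cl2, CH2Cl2, 0 °C) gives racemic ethyl 2-chloro-3-[3-methoxy-4-(triisopropylsilyloxy)phenyl]-3-oxopropanoate F3.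
- F3 alkylates phenol 16 (K2CO3, acetone) to the α-aryloxy β-keto ester F4, whose C8'' epimerises freely.
- Noyori–Ikariya transfer hydrogenation with dynamic kinetic resolution (RuCl[(R,R)-TsDPEN](p-cymene), HCO2H/Et3N, CH2Cl2) should give the syn hydroxy ester, ethyl (2R,3S)-2-aryloxy-3-hydroxy-3-arylpropanoate F5, as is established for α-alkoxy β-keto esters.
- LiBH4 (THF, 0 °C) reduces the ester to the diol.

This sets out from 16 and 20 and comes back at 23.

Further compounds
F1 | step 6 | (4S,5S)-4-{2-[4-(allyloxy)-3-methoxyphenyl]-1,3-dithian-2-yl}-5-(d-menthyloxy)dihydrofuran-2(3H)-one | O=C1O[C@H](O[C@H]2C[C@@H](C)CC[C@@H]2C(C)C)[C@@H](C2(c3ccc(OCC=C)c(OC)c3)SCCCS2)C1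
F0 | step 9 | none | none
F2 | step 14 | ethyl 3-[3-methoxy-4-(triisopropylsilyloxy)phenyl]-3-oxopropanoate | CCOC(=O)CC(=O)c1ccc(O[Si](C(C)C)(C(C)C)C(C)C)c(OC)c1
F3 | step 14 | ethyl 2-chloro-3-[3-methoxy-4-(triisopropylsilyloxy)phenyl]-3-oxopropanoate (racemic) | CCOC(=O)C(Cl)C(=O)c1ccc(O[Si](C(C)C)(C(C)C)C(C)C)c(OC)c1
F4 | step 14 | ethyl 2-(4-{(1R,3aS,4R,6aS)-4-[3,5-dimethoxy-4-(triisopropylsilyloxy)phenyl]tetrahydro-1H,3H-furo[3,4-c]furan-1-yl}-2-methoxyphenoxy)-3-[3-methoxy-4-(triisopropylsilyloxy)phenyl]-3-oxopropanoate (C2 epimers) | CCOC(=O)C(Oc1ccc([C@@H]2OC[C@@H]3[C@H]2CO[C@H]3c2cc(OC)c(O[Si](C(C)C)(C(C)C)C(C)C)c(OC)c2)cc1OC)C(=O)c1ccc(O[Si](C(C)C)(C(C)C)C(C)C)c(OC)c1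
F5 | step 14 | ethyl (2R,3S)-2-(4-{(1R,3aS,4R,6aS)-4-[3,5-dimethoxy-4-(triisopropylsilyloxy)phenyl]tetrahydro-1H,3H-furo[3,4-c]furan-1-yl}-2-methoxyphenoxy)-3-hydroxy-3-[3-methoxy-4-(triisopropylsilyloxy)phenyl]propanoate | CCOC(=O)[C@H](Oc1ccc([C@@H]2OC[C@@H]3[C@H]2CO[C@H]3c2cc(OC)c(O[Si](C(C)C)(C(C)C)C(C)C)c(OC)c2)cc1OC)[C@@H](O)c1ccc(O[Si](C(C)C)(C(C)C)C(C)C)c(OC)c1
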